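## The problem

The target **14** is a flavanone. It is a chroman-4-one (rings A and C) carrying a 3,4-dimethoxyphenyl group (ring B) at C2, with ring A methoxylated at C5, C7 and C8 so that C6 is its only CH. There is one stereocentre, (S)-C2, and nothing else in the molecule can relay chirality to it, so it must come from a catalyst or reagent. That centre is fragile: it is benzylic, bears the ring oxygen and lies beta to the C4 ketone, so base or hot acid opens ring C by retro-oxa-Michael elimination and recloses it without memory of configuration. C2 should therefore be set late, under neutral conditions, with all five methyl ethers already in place. The second problem is regiochemical: ring A is a 1,2,3,5-tetraoxygenated benzene, and the carbonyl carbon must be attached at C4a, between O1 and the C5 methoxy group, and not at the equally activated C6. The electron-rich rings tolerate neither strong oxidants nor strong Lewis acids, which cleave the C5 ether peri to the carbonyl first. The enabling feature is that C4 lies between the aryl carbon C4a and C3, while C2 is bonded to both O1 and ring B. Ring C is therefore the sum of an ortho-iodophenol (C4a–I and O1–H), carbon monoxide (C4) and an arylacetylene (C3, C2 and ring B), and the flat flavone so formed has a prochiral C2=C3 bond from which C2 can be set by hydrogenation.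

## Retrosynthesis

**14 ⇒ 13.** The C2–H and C3–H bonds are removed first, which takes **14** back to flavone **13**. The neighbouring cut, O1–C2 alone (asymmetric oxa-Michael closure of a ring-opened enone), relies on the same equilibrium that racemises flavanones and is unfavourable when the ketone is flanked by a methoxy group. Flavone **13** has no stereocentre, is configurationally indifferent to acid and base, and can be purified freely. The forward reaction must reduce an electron-rich vinylogous ester alkene from one face only, leave the C4 ketone alone and run without base. A rhodium hydride held on the C4 carbonyl by a thiourea hydrogen bond meets these demands.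

**13 ⇒ 8 + 9 + 10.** Three bonds of ring C are cut at once: C4a–C4, C4–C3 and O1–C2. This leaves iodophenol **8**, arylacetylene **9** and carbon monoxide **10**. The classical alternative builds ring C by condensation from an ortho-hydroxyacetophenone. That route needs the acyl group placed on ring A by electrophilic substitution, which is the regiochemical choice that cannot be trusted, and it ends with an acidic cyclodehydration that endangers the C5 ether. In the carbonylative cut the iodine marks C4a unambiguously and every carbon of ring C arrives in one operation. Alkyne **9** and **10** are commercial, and **8** is a benzene with one halogen. The forward step must insert CO before the alkyne couples and must close 6-endo and not 5-exo.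

**8 ⇒ 7 ⇒ 5.** The C–I bond is cut next, after the phenol is masked as its MOM ether **7**. Direct iodination of the free phenol would be divided between the position ortho to the hydroxyl and the position para to it, both flanked by methoxy groups. Directed ortho-metalation of MOM ether **5** through aryllithium **6** is preferred, because the MOM group is a stronger director than a methyl ether and the required CH is its only ortho hydrogen. Arene **5** carries no halogen and only ether functions. The forward reaction needs lithiation next to the MOM ether and not between the two methoxy groups, followed by mild acid release of the phenol without loss of iodine.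

**5 ⇒ 4 ⇒ 2 ⇒ 1.** The C8 oxygen is traced back to a formyl group: methyl ether **5** comes from phenol **4**, and **4** from aldehyde **2** by Dakin-type oxidation through formate **3**. Aldehyde **2** is the MOM ether of commercial 2-hydroxy-4,6-dimethoxybenzaldehyde **1**. In **1** the three oxygens are already differentiated (one free hydroxyl, the future O1, and two methyl ethers) and the formyl group marks the carbon that must be oxygenated. A route through a symmetrical catechol would not tell the two adjacent oxygens apart. The forward sequence needs aryl migration in the peracid oxidation, which the three donor groups ensure, and a protecting group that survives it.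

## Roads not taken

**Alternative 1:** The cut removes C3 as a one-carbon unit (bonds C2–C3 and C3–C4) and contracts ring C to a benzofuran.
- Forward: the 3-silyloxy-2-arylbenzofuran A2 would take up methylene from a chiral zinc carbenoid (Et2Zn, CH2I2, chiral ligand) to give siloxycyclopropane A1. Cleavage of the ring-fusion bond of A1, with protonation at the aryl-bearing carbon, would expand the ring to **14**.
- Merits: C4 arrives as a ketone and no pressure equipment is needed. The stereocentre is created as a fully substituted carbon that cannot epimerise while locked in A1. In this respect the route is better than the chosen one, where the configured C2–H is exposed from the moment it is made.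
- Weak points: the alkene of A2 is tetrasubstituted, is part of an aromatic furan and has no hydroxyl to anchor the zinc reagent. Enantioselective methylene transfer is established for allylic alcohols and simple silyl enol ethers, not for this substrate class, so the stereo-determining step would be method development. The ring opening must break the internal bond specifically and protonate a carbon bearing an aryloxy group and an electron-rich aryl group with defined stereochemistry. Fluoride or base at that stage can expel the phenoxide and racemise the product. A2 is no simpler than flavone **13** and poses the same ring A regiochemical problem.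
- Comparison: against the configurational safety of A1, the chosen plan offers steps that all belong to known reaction types, and a stereocentre made in the last step that only has to survive isolation.

**Alternative 2:** The cut is the O1–C8a bond.
- Forward: acylhydroquinone A4, carrying the (S)-configured secondary alcohol, would be oxidised with Ag2O to acylquinone A5. The hydroxyl adds to the quinone carbon next to the acyl group, and Na2S2O4 work-up returns the 5,8-dihydroxyflavanone A3. Methylation of both phenols would then give **14**.
- Merits: the stereocentre is set on an open chain by dependable carbonyl chemistry. The closure forms the aryl–oxygen bond and not the C2–O bond, so configuration is carried through untouched. No asymmetric hydrogenation of a vinylogous ester is needed, which removes the least secure step of the chosen plan. Here the alternative is better.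
- Weak points: A3 is not the target. Two phenols, one of them the hydrogen-bonded 5-hydroxyl, must be methylated on a finished flavanone, and the base this needs opens ring C and racemises C2. A4 is a beta-hydroxy ketone prone to dehydration and retro-aldol cleavage under oxidative or basic conditions. A5 offers a second unsubstituted quinone position to nucleophiles, and A3 is an air-sensitive hydroquinone.
- Comparison: the chosen plan installs all five methyl ethers before ring C exists and makes the stereocentre under neutral hydrogen, which is what it sets against the stereochemical security of the open-chain approach.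

**Alternative 3:** The cut is a retro hetero-Diels–Alder reaction across C3–C4 and O1–C2.
- Forward: a chiral phosphoric acid would dehydrate salicyl alcohol A7 to ortho-quinone methide A9, which adds styrene A8 to give flavan A6. The C4 methylene of A6 must then be oxidised to the ketone to reach **14**.
- Merits: this is the most convergent construction of the three. Ring and stereocentre form in one step from two simple partners, the polarity of the electron-rich styrene guarantees the aryl group at C2, and the stereocentre is reached in fewer steps than in the chosen plan. A8 is as accessible as **9**.
- Weak points: A8 has no hydrogen-bond donor to hold it in the chiral ion pair, and an electron-rich styrene can add stepwise through a benzylic cation, so enantiocontrol is doubtful. A9, with three methoxy donors, is a stabilised and sluggish heterodiene. A6 is also at the wrong oxidation level. Oxidising C4 in the presence of C2–H, which is benzylic to the dimethoxyphenyl ring and alpha to oxygen, risks attack at C2 or dehydrogenation with loss of the stereocentre, and costs at least two further steps.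
- Comparison: the chosen plan brings C4 in as carbon monoxide at the correct oxidation level and pays for this with a separate asymmetric step.

Key step: step 6

Assumption: compounds **1**, **9** and **10** are taken as commercial. The sense of induction of the hydrogenation ligand is not asserted; the ligand enantiomer is specified only as the one that delivers hydrogen to the Re face of C2.

## Route

Step 1
Reactants: 1 2-hydroxy-4,6-dimethoxybenzaldehyde
Product: 2 2,4-dimethoxy-6-(methoxymethoxy)benzaldehyde
Conditions: MOMCl, i-Pr2NEt, CH2Cl2, 0 °C to reflux
Reagents that add atoms: chloromethyl methyl ether (MOMCl), COCCl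
Why: O-alkylation of the only phenol with an alpha-chloro ether (MOM protection); the amine base and gentle heating should overcome the hydrogen bond to the aldehyde. The MOM group is chosen because it later serves as the ortho-directing group in step 4.

Step 2
Reactants: 2 2,4-dimethoxy-6-(methoxymethoxy)benzaldehyde
Product: 4 2,4-dimethoxy-6-(methoxymethoxy)phenol, via aryl formate 3 (not isolated)
Conditions: mCPBA, CH2Cl2, 0 °C to rt; aq. NaHCO3 wash; then K2CO3 (cat.), MeOH, rt
Reagents that add atoms: 3-chloroperoxybenzoic acid (mCPBA), OOC(=O)c1cccc(Cl)c1
Why: Dakin-type oxidation run as a Baeyer–Villiger reaction: the trioxygenated aryl group should migrate in preference to hydride to give formate 3, which catalytic K2CO3 in MeOH transesterifies to phenol 4. The MOM and methyl ethers are inert to the peracid and to methanolysis.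

Step 3
Reactants: 4 2,4-dimethoxy-6-(methoxymethoxy)phenol
Product: 5 1,2,5-trimethoxy-3-(methoxymethoxy)benzene
Conditions: MeI, K2CO3, acetone, reflux
Reagents that add atoms: iodomethane, CI
Why: Williamson ether synthesis on the only free phenol; the MOM ether keeps the future O1 distinct from the three methyl ethers.

Step 4
Reactants: 5 1,2,5-trimethoxy-3-(methoxymethoxy)benzene
Product: 7 2-iodo-1,4,5-trimethoxy-3-(methoxymethoxy)benzene, via aryllithium 6 (not isolated)
Conditions: n-BuLi, THF, −20 to 0 °C; then I2, THF, −78 °C to rt
Reagents that add atoms: iodine, II
Why: Directed ortho-metalation followed by iodinolysis: the MOM ether is a stronger director than methoxy and can chelate lithium through its second oxygen, so deprotonation should occur at the CH flanked by OMOM and OMe and not at the CH between two methoxy groups. Aryllithium 6 is then trapped by iodine at the same carbon.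

Step 5
Reactants: 7 2-iodo-1,4,5-trimethoxy-3-(methoxymethoxy)benzene
Product: 8 2-iodo-3,5,6-trimethoxyphenol
Conditions: 2 M HCl in MeOH, rt
Reagents that add atoms: none
Why: Acid-catalysed acetal exchange (MOM cleavage) with methanol as acceptor; dilute acid at room temperature is chosen so that the electron-rich aryl iodide is not protodeiodinated, and the methyl ethers are untouched.

Step 6
Reactants: 8 2-iodo-3,5,6-trimethoxyphenol; 9 4-ethynyl-1,2-dimethoxybenzene; 10 carbon monoxide
Product: 13 2-(3,4-dimethoxyphenyl)-5,7,8-trimethoxy-4H-chromen-4-one, via ynone 11 (not isolated), via enaminone 12 (not isolated)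
Conditions: PdCl2(PPh3)2 (5 mol %), CO (20 bar), Et2NH, 120 °C, autoclave
Reagents that add atoms: none
Why: This is a carbonylative Sonogashira-type coupling followed by amine-mediated heteroannulation, the known palladium-catalysed carbonylative annulation of ortho-iodophenols with terminal alkynes to flavones. PdCl2(PPh3)2 is reduced in situ to zerovalent palladium, which inserts into the C–I bond of 8; CO insertion then gives an aroyl complex of divalent palladium, helped by the ready migration of the electron-rich, doubly ortho-substituted aryl group. Amine-assisted coupling with alkyne 9 and reductive elimination form C4a–C4 and C4–C3 and release ynone 11. Diethylamine adds to 11 in conjugate fashion to give enaminone 12, and the ortho-phenol oxygen then attacks the amine-bearing carbon and expels diethylamine, which makes O1–C2. The pyranone ring therefore closes in the 6-endo mode (6-endo-dig with respect to the ynone, carried out as a 6-endo-trig addition–elimination on 12). No stereocentre is formed. The step needs 6-endo closure over 5-exo closure to the aurone, and carbonylative over direct coupling to a 2-arylbenzofuran; the secondary amine secures the first by making the beta-carbon the only electrophilic site, and CO pressure secures the second. The iodine position in 8, fixed in step 4, dictates the 5,7,8-trimethoxy pattern.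

Step 7
Reactants: 13 2-(3,4-dimethoxyphenyl)-5,7,8-trimethoxy-4H-chromen-4-one
Product: 14 (2S)-2-(3,4-dimethoxyphenyl)-5,7,8-trimethoxy-2,3-dihydro-4H-chromen-4-one
Conditions: H2 (50 bar), [Rh(cod)Cl]2 (1 mol %), 1-[3,5-bis(trifluoromethyl)phenyl]-3-{1-[1',2-bis(diphenylphosphino)ferrocenyl]ethyl}thiourea (single enantiomer, 2.2 mol %), CH2Cl2, 35 °C
Reagents that add atoms: none
Why: Rhodium-catalysed asymmetric hydrogenation of a chromone C2=C3 bond with a bisphosphine–thiourea ligand: the thiourea N–H groups hydrogen-bond to the C4 carbonyl oxygen and hold the vinylogous ester on the chiral rhodium hydride, so hydrogen should be delivered to the Re face of C2 (ligand enantiomer chosen accordingly), which gives (S)-C2. The catalyst should reduce the alkene and not the ketone, and the neutral, base-free medium avoids ring opening of the flavanone and hence racemisation.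

## Compound list

1 | 2-hydroxy-4,6-dimethoxybenzaldehyde | COc1cc(O)c(C=O)c(OC)c1 | starting material
2 | 2,4-dimethoxy-6-(methoxymethoxy)benzaldehyde | COCOc1cc(OC)cc(OC)c1C=O | intermediate
3 | 2,4-dimethoxy-6-(methoxymethoxy)phenyl formate (not isolated) | COCOc1cc(OC)cc(OC)c1OC=O | intermediate
4 | 2,4-dimethoxy-6-(methoxymethoxy)phenol | COCOc1cc(OC)cc(OC)c1O | intermediate
5 | 1,2,5-trimethoxy-3-(methoxymethoxy)benzene | COCOc1cc(OC)cc(OC)c1OC | intermediate
6 | [3,4,6-trimethoxy-2-(methoxymethoxy)phenyl]lithium (not isolated) | [Li]c1c(OC)cc(OC)c(OC)c1OCOC | intermediate
7 | 2-iodo-1,4,5-trimethoxy-3-(methoxymethoxy)benzene | COCOc1c(I)c(OC)cc(OC)c1OC | intermediate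
8 | 2-iodo-3,5,6-trimethoxyphenol | COc1cc(OC)c(I)c(O)c1OC | intermediate
9 | 4-ethynyl-1,2-dimethoxybenzene | C#Cc1ccc(OC)c(OC)c1 | starting material
10 | carbon monoxide | [C-]#[O+] | starting material
11 | 3-(3,4-dimethoxyphenyl)-1-(2-hydroxy-3,4,6-trimethoxyphenyl)prop-2-yn-1-one (not isolated) | COc1ccc(C#CC(=O)c2c(O)c(OC)c(OC)cc2OC)cc1OC | intermediate
12 | (E)-3-(diethylamino)-3-(3,4-dimethoxyphenyl)-1-(2-hydroxy-3,4,6-trimethoxyphenyl)prop-2-en-1-one (not isolated) | CCN(CC)/C(=C/C(=O)c1c(O)c(OC)c(OC)cc1OC)c1ccc(OC)c(OC)c1 | intermediate
13 | 2-(3,4-dimethoxyphenyl)-5,7,8-trimethoxy-4H-chromen-4-one | COc1ccc(-c2cc(=O)c3c(OC)cc(OC)c(OC)c3o2)cc1OC | intermediate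
14 | (2S)-2-(3,4-dimethoxyphenyl)-5,7,8-trimethoxy-2,3-dihydro-4H-chromen-4-one | COc1ccc([C@@H]2CC(=O)c3c(OC)cc(OC)c(OC)c3O2)cc1OC | target

## Step count and risks

Total step count: 7. Longest linear sequence: 7 steps (1 to 14); alkyne 9 and carbon monoxide 10 enter at step 6.

**Step 6 (key step).**
- What may go wrong: oxidative addition into the C–I bond of 8 is slow, because the bond is flanked by OH and OMe on a very electron-rich ring, and this leaves room for reductive loss of iodine. The aroyl-palladium intermediate may be intercepted by diethylamine (aminocarbonylation). The alkyne may couple before CO inserts, after which the phenol closes onto the alkyne. 5-exo closure is the remaining leak.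
- Fallback (no palladium and no CO, known organolithium chemistry): it sets out from 5 and 9 and comes back at 11. Alkyne 9 is deprotonated with n-BuLi in THF and formylated with DMF to 3-(3,4-dimethoxyphenyl)prop-2-ynal F1. Arene 5 is lithiated as in step 4 to 6, which adds to F1 to give racemic 3-(3,4-dimethoxyphenyl)-1-[3,4,6-trimethoxy-2-(methoxymethoxy)phenyl]prop-2-yn-1-ol F2. MnO2 in CH2Cl2 oxidises this doubly activated alcohol to 3-(3,4-dimethoxyphenyl)-1-[3,4,6-trimethoxy-2-(methoxymethoxy)phenyl]prop-2-yn-1-one F3. HCl in MeOH removes the MOM group and the route is rejoined at ynone 11, which Et2NH in EtOH at reflux closes through 12 to flavone 13. This fallback shares the lithiation of step 4 and its regiochemical demand.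

**Step 7.**
- What may go wrong: low conversion or poor facial selectivity, because the C5 methoxy group peri to the carbonyl can disturb the thiourea–carbonyl hydrogen bond and the 2-aryl vinylogous ester is electron-rich and slow to hydrogenate. Over-reduction of the ketone and racemisation by ring opening during handling are further risks.
- Fallback (reduce through to the alcohol, then restore the ketone): it sets out from 13 and comes back at 14. Flavone 13 is hydrogenated with the ruthenium–carbene catalyst formed from Ru(cod)(2-methylallyl)2, 1,3-bis[1-(naphthalen-1-yl)ethyl]-4,5-dihydroimidazolium tetrafluoroborate (the enantiomer leading to the 2S series) and KOt-Bu under H2 in toluene/hexane. This system reduces both the alkene and the ketone of flavones and should give (2S,4S)-2-(3,4-dimethoxyphenyl)-5,7,8-trimethoxychroman-4-ol F4, the cis alcohol. Dess–Martin periodinane buffered with NaHCO3 in CH2Cl2 then re-oxidises C4 without touching C2 and gives 14.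

**Step 4.**
- What may go wrong: regiochemical leakage of the lithiation, with deprotonation at the CH between the two methoxy groups competing with the CH next to the MOM ether.
- Fallback (iodine placed by electrophilic substitution before the oxidation, under control of the chelated phenol): it sets out from 1 and comes back at 7. Aldehyde 1 is iodinated with benzyltrimethylammonium dichloroiodate and NaHCO3 in CH2Cl2/MeOH ortho to the hydroxyl, as is established for the corresponding acetophenone, to give 2-hydroxy-3-iodo-4,6-dimethoxybenzaldehyde F5. MOMCl and i-Pr2NEt give 3-iodo-4,6-dimethoxy-2-(methoxymethoxy)benzaldehyde F6. mCPBA converts F6 into 3-iodo-4,6-dimethoxy-2-(methoxymethoxy)phenyl formate F7, and K2CO3 in MeOH releases 3-iodo-4,6-dimethoxy-2-(methoxymethoxy)phenol F8. MeI and K2CO3 in acetone then give 7, and the route continues with step 5.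

## Further compounds

F1 | step 6 | 3-(3,4-dimethoxyphenyl)prop-2-ynal | COc1ccc(C#CC=O)cc1OC
F2 | step 6 | rac-3-(3,4-dimethoxyphenyl)-1-[3,4,6-trimethoxy-2-(methoxymethoxy)phenyl]prop-2-yn-1-ol | COc1ccc(C#CC(O)c2c(OCOC)c(OC)c(OC)cc2OC)cc1OC
F3 | step 6 | 3-(3,4-dimethoxyphenyl)-1-[3,4,6-trimethoxy-2-(methoxymethoxy)phenyl]prop-2-yn-1-one | COc1ccc(C#CC(=O)c2c(OCOC)c(OC)c(OC)cc2OC)cc1OC
F4 | step 7 | (2S,4S)-2-(3,4-dimethoxyphenyl)-5,7,8-trimethoxychroman-4-ol | COc1ccc([C@@H]2C[C@H](O)c3c(OC)cc(OC)c(OC)c3O2)cc1OC
F5 | step 4 | 2-hydroxy-3-iodo-4,6-dimethoxybenzaldehyde | COc1cc(OC)c(I)c(O)c1C=O
F6 | step 4 | 3-iodo-4,6-dimethoxy-2-(methoxymethoxy)benzaldehyde | COCOc1c(I)c(OC)cc(OC)c1C=O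
F7 | step 4 | 3-iodo-4,6-dimethoxy-2-(methoxymethoxy)phenyl formate | COCOc1c(I)c(OC)cc(OC)c1OC=O
F8 | step 4 | 3-iodo-4,6-dimethoxy-2-(methoxymethoxy)phenol | COCOc1c(I)c(OC)cc(OC)c1O
A1 | alternative 1 | 1a-(3,4-dimethoxyphenyl)-3,4,6-trimethoxy-6b-(trimethylsilyloxy)-1a,6b-dihydro-1H-cyclopropa[b]benzofuran (single enantiomer) | COc1ccc(cc1OC)[C@@]23Oc4c(OC)c(OC)cc(OC)c4[C@]2(O[Si](C)(C)C)C3
A2 | alternative 1 | 2-(3,4-dimethoxyphenyl)-4,6,7-trimethoxy-3-(trimethylsilyloxy)benzofuran | COc1ccc(cc1OC)-c1oc2c(OC)c(OC)cc(OC)c2c1O[Si](C)(C)C
A3 | alternative 2 | (S)-2-(3,4-dimethoxyphenyl)-5,8-dihydroxy-7-methoxychroman-4-one | COc1ccc([C@@H]2CC(=O)c3c(O)cc(OC)c(O)c3O2)cc1OC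
A4 | alternative 2 | (S)-1-(2,5-dihydroxy-4-methoxyphenyl)-3-(3,4-dimethoxyphenyl)-3-hydroxypropan-1-one | COc1ccc([C@@H](O)CC(=O)c2cc(O)c(OC)cc2O)cc1OC
A5 | alternative 2 | (S)-2-[3-(3,4-dimethoxyphenyl)-3-hydroxypropanoyl]-5-methoxycyclohexa-2,5-diene-1,4-dione | COc1ccc([C@@H](O)CC(=O)C2=CC(=O)C(OC)=CC2=O)cc1OC
A6 | alternative 3 | (S)-2-(3,4-dimethoxyphenyl)-5,7,8-trimethoxychroman | COc1ccc([C@@H]2CCc3c(OC)cc(OC)c(OC)c3O2)cc1OC
A7 | alternative 3 | 2-(hydroxymethyl)-3,5,6-trimethoxyphenol | OCc1c(O)c(OC)c(OC)cc1OC
A8 | alternative 3 | 4-ethenyl-1,2-dimethoxybenzene | C=Cc1ccc(OC)c(OC)c1
A9 | alternative 3 | 2,3,5-trimethoxy-6-methylidenecyclohexa-2,4-dien-1-one | C=C1C(=O)C(OC)=C(OC)C=C1OC
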